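**Retrosynthetic overview**
1. Benzofuran numbering is used (O1, C2, C3, C3a, C4–C7, C7a). Ring A is the benzene ring of the benzofuran, ring B the dihydrofuran, ring C the 4-hydroxyphenyl ring.
2. Late disconnections: the two aryl MOM acetals; the enone C=C (Claisen–Schmidt, C5 acetyl plus a ring C aldehyde); the tertiary C–OH (Markovnikov hydration of a C2 isopropenyl group).
3. Key disconnection: ring B is the only ring that is built (rings A and C are bought). It is cut at O1–C7a and C2–C3 together, back to 3-acetyl-6-fluoro-2-(methoxymethoxy)benzaldehyde and methacrolein diacetate, which acts as an umpoled O–C2 donor under iridium catalysis.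
4. Enabling feature: in ring A, C7a is para to the C5 acyl carbon and ortho to C3a, the carbon that bears C3. A fluoride on C7a is therefore SNAr-active and within five-ring reach of the oxygen on C2 once C3 (as CHO) has accepted C2. The vicinal O–C2/O–C3 pair lets the acetyl group leave O–C2 only after the C–C bond exists.
5. The arene comes from 2-bromo-5-fluorophenol by ortho-formylation, MOM capping and Stille acetylation.

Key step: step 4

Assumption (remark on the chemistry): (R)-SEGPHOS is taken to direct addition to the aldehyde face that gives (S) at C3, by analogy with allylations and anti-crotylations run with the same catalyst family. If the sense is opposite, (S)-SEGPHOS is used and nothing else changes.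

Step 1
Reactants: 1 2-bromo-5-fluorophenol
Product: 2 3-bromo-6-fluoro-2-hydroxybenzaldehyde
Conditions: MgCl2, Et3N, (CH2O)n, MeCN, reflux; then 1 M HCl
Reagents that add atoms: paraformaldehyde (as formaldehyde) C=O
Why: Casnati–Skattebøl ortho-formylation, in which the ArOMgCl phenoxide delivers formaldehyde only ortho to oxygen, and the single free ortho carbon lies between OH and F.

Step 2
Reactants: 2 3-bromo-6-fluoro-2-hydroxybenzaldehyde
Product: 3 3-bromo-6-fluoro-2-(methoxymethoxy)benzaldehyde
Conditions: MOMCl, iPr2NEt, CH2Cl2, 0 °C to rt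
Reagents that add atoms: chloromethyl methyl ether (MOMCl) COCCl
Why: Williamson-type O-alkylation of the acidic salicylaldehyde OH to an aryl MOM acetal, an alkyl-type cap that cannot migrate to O–C3 and keeps ring A free of a deactivating phenoxide in the later SNAr.

Step 3
Reactants: 3 3-bromo-6-fluoro-2-(methoxymethoxy)benzaldehyde
Product: 5 3-acetyl-6-fluoro-2-(methoxymethoxy)benzaldehyde, via enol ether 4 (not isolated)
Conditions: Bu3SnC(OEt)=CH2, PdCl2(PPh3)2 (5 mol %), toluene, 100 °C; then 1 M HCl, THF, 0 °C, brief
Reagents that add atoms: tributyl(1-ethoxyvinyl)stannane CCCC[Sn](CCCC)(CCCC)C(=C)OCC; water O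
Why: Migita–Kosugi–Stille coupling of the aryl bromide with a masked acetyl anion under neutral conditions that spare CHO and the C–F bond, followed by fast hydrolysis of the aryl enol ether.

Step 4
Reactants: 5 3-acetyl-6-fluoro-2-(methoxymethoxy)benzaldehyde; 6 2-methylprop-2-ene-1,1-diyl diacetate (methacrolein diacetate)
Product: 9 (2R,3S)-5-acetyl-4-(methoxymethoxy)-2-(prop-1-en-2-yl)-2,3-dihydro-1-benzofuran-3-yl acetate, via anti adduct 7 (not isolated), via acetyl-shifted alcohol 8 (not isolated)
Conditions: [Ir(cod)Cl]2 (2.5 mol %), (R)-SEGPHOS (5 mol %), 4-cyano-3-nitrobenzoic acid (10 mol %), Cs2CO3 (20 mol %), iPrOH (2 equiv), THF, 80 °C; then Cs2CO3 (3 equiv), DMSO, 60 °C, same flask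
Reagents that add atoms: none
Why: Proposed new method: the cyclometallated complex formed in situ from [Ir(cod)Cl]2, (R)-SEGPHOS and the nitrobenzoic acid ionises one acetate of 6 to a 1-acetoxy-2-methyl-π-allyl complex of trivalent iridium, whose (E)-σ-allyl form adds through a closed chair to the aldehyde of 5 at the acetoxy-bearing carbon (C2–C3 bond, 7), while 2-propanol returns the metal to its monovalent state. The added Cs2CO3 then lets the acetyl group walk from O–C2 to the neighbouring O–C3 through a five-membered orthoester anion (8), and the freed C2 alkoxide attacks C7a, para to the acetyl ketone, in an addition–elimination SNAr that expels fluoride (O1–C7a bond). The closest known reaction types are the iridium-catalysed transfer-hydrogenative anti-(α-acyloxy)allylation of aldehydes with acrolein gem-dicarboxylates, base-induced 1,2-acyl migration in diol monoesters and intramolecular SNAr etherification of 4-fluoroaryl ketones; the 2-methyl donor and the merger into one annulation are new. Ring B closes in a 5-exo-trig mode at the ipso carbon (Meisenheimer adduct) and irreversibly, so it drains the acyl-shift equilibrium. C3 is set by the ligand-controlled aldehyde face and C2 relative to it (anti, which becomes trans in ring B) by the pseudo-equatorial acetoxy group of the (E)-σ-allyl chair, and neither centre is touched afterwards because only O–acyl and O–aryl bonds change. The substrate secures the selectivity needed: the aldehyde outruns the ketone in carbonyl addition, fluoride sits only on C7a, O–C3 could close only a four-membered ring, O–C4 is capped as its MOM ether, and the side chain is kept at the alkene level so that no tertiary alkoxide can close a chroman.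

Step 5
Reactants: 9 (2R,3S)-5-acetyl-4-(methoxymethoxy)-2-(prop-1-en-2-yl)-2,3-dihydro-1-benzofuran-3-yl acetate
Product: 10 (2S,3S)-5-acetyl-2-(2-hydroxypropan-2-yl)-4-(methoxymethoxy)-2,3-dihydro-1-benzofuran-3-yl acetate
Conditions: Co(acac)2 (20 mol %), PhSiH3, O2 (1 atm), THF, rt
Reagents that add atoms: dioxygen O=O
Why: Mukaiyama hydration, in which hydrogen-atom transfer from the hydride formed from Co(acac)2 and PhSiH3 gives the tertiary radical that O2 captures, so the Markovnikov alcohol forms without touching ketone, ester, acetal or either stereocenter (the C2 descriptor changes only through CIP ranking).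

Step 6
Reactants: 10 (2S,3S)-5-acetyl-2-(2-hydroxypropan-2-yl)-4-(methoxymethoxy)-2,3-dihydro-1-benzofuran-3-yl acetate; 11 4-(methoxymethoxy)benzaldehyde
Product: 12 (E)-1-[(2S,3S)-3-hydroxy-2-(2-hydroxypropan-2-yl)-4-(methoxymethoxy)-2,3-dihydro-1-benzofuran-5-yl]-3-[4-(methoxymethoxy)phenyl]prop-2-en-1-one
Conditions: KOH, EtOH, rt; then 1 M HCl to pH 6
Reagents that add atoms: none
Why: Claisen–Schmidt condensation (aldol addition, E1cB dehydration) gives the thermodynamic E-enone and hydroxide saponifies the C3 acetate in the same flask, while the MOM cap on O–C4 blocks flavanone closure and phenoxide-driven loss of acetate from C3.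

Step 7
Reactants: 12 (E)-1-[(2S,3S)-3-hydroxy-2-(2-hydroxypropan-2-yl)-4-(methoxymethoxy)-2,3-dihydro-1-benzofuran-5-yl]-3-[4-(methoxymethoxy)phenyl]prop-2-en-1-one
Product: 13 brosimacutin G, (E)-1-[(2S,3S)-3,4-dihydroxy-2-(2-hydroxypropan-2-yl)-2,3-dihydro-1-benzofuran-5-yl]-3-(4-hydroxyphenyl)prop-2-en-1-one
Conditions: NaHSO4·SiO2, CH2Cl2, rt
Reagents that add atoms: none
Why: Heterogeneous mild-acid hydrolysis of phenolic MOM acetals, chosen because it works at room temperature in a non-nucleophilic solvent and should leave the C3 benzylic alcohol, the tertiary alcohol and the enone alone.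

**Compound list**
1 | 2-bromo-5-fluorophenol | Oc1cc(F)ccc1Br | starting material
2 | 3-bromo-6-fluoro-2-hydroxybenzaldehyde | O=Cc1c(O)c(Br)ccc1F | intermediate
3 | 3-bromo-6-fluoro-2-(methoxymethoxy)benzaldehyde | COCOc1c(Br)ccc(F)c1C=O | intermediate
4 | 3-(1-ethoxyvinyl)-6-fluoro-2-(methoxymethoxy)benzaldehyde (not isolated) | C=C(OCC)c1ccc(F)c(C=O)c1OCOC | intermediate
5 | 3-acetyl-6-fluoro-2-(methoxymethoxy)benzaldehyde | CC(=O)c1ccc(F)c(C=O)c1OCOC | intermediate
6 | 2-methylprop-2-ene-1,1-diyl diacetate (methacrolein diacetate) | C=C(C)C(OC(C)=O)OC(C)=O | starting material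
7 | (1S,2R)-1-[3-acetyl-6-fluoro-2-(methoxymethoxy)phenyl]-1-hydroxy-3-methylbut-3-en-2-yl acetate (not isolated) | C=C(C)[C@@H](OC(C)=O)[C@@H](O)c1c(F)ccc(C(C)=O)c1OCOC | intermediate
8 | (1S,2R)-1-[3-acetyl-6-fluoro-2-(methoxymethoxy)phenyl]-2-hydroxy-3-methylbut-3-en-1-yl acetate (not isolated) | C=C(C)[C@@H](O)[C@@H](OC(C)=O)c1c(F)ccc(C(C)=O)c1OCOC | intermediate
9 | (2R,3S)-5-acetyl-4-(methoxymethoxy)-2-(prop-1-en-2-yl)-2,3-dihydro-1-benzofuran-3-yl acetate (trans) | C=C(C)[C@H]1Oc2ccc(C(C)=O)c(OCOC)c2[C@@H]1OC(C)=O | intermediate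
10 | (2S,3S)-5-acetyl-2-(2-hydroxypropan-2-yl)-4-(methoxymethoxy)-2,3-dihydro-1-benzofuran-3-yl acetate (trans) | CC(C)(O)[C@H]1Oc2ccc(C(C)=O)c(OCOC)c2[C@@H]1OC(C)=O | intermediate
11 | 4-(methoxymethoxy)benzaldehyde | COCOc1ccc(C=O)cc1 | starting material
12 | (E)-1-[(2S,3S)-3-hydroxy-2-(2-hydroxypropan-2-yl)-4-(methoxymethoxy)-2,3-dihydro-1-benzofuran-5-yl]-3-[4-(methoxymethoxy)phenyl]prop-2-en-1-one | CC(C)(O)[C@H]1Oc2ccc(C(=O)/C=C/c3ccc(OCOC)cc3)c(OCOC)c2[C@@H]1O | intermediate
13 | brosimacutin G | CC(C)(O)[C@H]1Oc2ccc(C(=O)/C=C/c3ccc(O)cc3)c(O)c2[C@@H]1O | target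

Total step count: 7. Longest linear sequence: 7 steps (1 to 13).

**Steps most likely to fail**

Step 4 (bears the label).
- What may go wrong: ionisation of the 1,1-disubstituted allyl donor may be slow. Transfer hydrogenation of the aldehyde or the aryl ketone may compete. Anti selectivity may erode at the crowded 2,6-disubstituted aldehyde. The acyl shift and SNAr stage may lag behind base-induced side reactions of surplus donor.
- Fallback with known chemistry, from 5 back to 12: a Nozaki–Hiyama–Kishi addition of 1-bromo-2-methylprop-1-ene (CrCl2, NiCl2 cat., DMF) takes the aldehyde and leaves the ketone, and should give the racemic allylic alcohol F1. A Sharpless kinetic resolution (Ti(OiPr)4, L-(+)-DIPT, t-BuOOH, CH2Cl2, −20 °C, stopped near half conversion) should epoxidise the faster (R)-alcohol to the erythro epoxy alcohol F2. Dilute HClO4 in THF/H2O should open the epoxide at the tertiary carbon, with the C2–O bond untouched, to the triol F3. Cs2CO3 in DMSO should close ring B by SNAr through the less hindered secondary alkoxide to the dihydrobenzofuran diol F4. Claisen–Schmidt condensation of F4 with 11 under the conditions of step 6 gives 12, so step 5 is bypassed as well.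

Step 7.
- What may go wrong: acid may ionise the C3 benzylic alcohol, which two ortho oxygens assist. That would lead to loss of water toward the aromatic benzofuran or to epimerisation before the less labile ring C acetal has gone.
- Fallback, from 10 back to 13: 10 is condensed with unprotected 4-hydroxybenzaldehyde (excess KOH, EtOH) to the mono-MOM chalcone F5. The only acetal left is the one ortho to the ketone. It is then removed by chelation with MgBr2·OEt2 in CH2Cl2 at or below rt, without Brønsted acid, to give 13.

Step 5.
- What may go wrong: the radical hydration may stop at the peroxide stage, reduce the alkene to isopropyl, or lose material by β-scission of the tertiary radical next to the aryloxy-bearing C2.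
- Fallback, a polar route from 9 back to 10: N-iodosuccinimide in aqueous acetone should add water at the tertiary carbon to give the iodohydrin F6. Radical deiodination (Bu3SnH, Et3B, air, toluene, rt) erases the extra stereocenter and gives 10.

**Further compounds**
F1 | step 4 | racemic 1-[4-fluoro-3-(1-hydroxy-3-methylbut-2-en-1-yl)-2-(methoxymethoxy)phenyl]ethan-1-one | CC(C)=CC(O)c1c(F)ccc(C(C)=O)c1OCOC
F2 | step 4 | 1-{4-fluoro-3-[(S)-[(2S)-3,3-dimethyloxiran-2-yl](hydroxy)methyl]-2-(methoxymethoxy)phenyl}ethan-1-one | CC1(C)O[C@H]1[C@@H](O)c1c(F)ccc(C(C)=O)c1OCOC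
F3 | step 4 | 1-{4-fluoro-2-(methoxymethoxy)-3-[(1S,2S)-1,2,3-trihydroxy-3-methylbutyl]phenyl}ethan-1-one | CC(C)(O)[C@@H](O)[C@@H](O)c1c(F)ccc(C(C)=O)c1OCOC
F4 | step 4 | 1-[(2S,3S)-3-hydroxy-2-(2-hydroxypropan-2-yl)-4-(methoxymethoxy)-2,3-dihydro-1-benzofuran-5-yl]ethan-1-one | CC(C)(O)[C@H]1Oc2ccc(C(C)=O)c(OCOC)c2[C@@H]1O
F5 | step 7 | (E)-1-[(2S,3S)-3-hydroxy-2-(2-hydroxypropan-2-yl)-4-(methoxymethoxy)-2,3-dihydro-1-benzofuran-5-yl]-3-(4-hydroxyphenyl)prop-2-en-1-one | CC(C)(O)[C@H]1Oc2ccc(C(=O)/C=C/c3ccc(O)cc3)c(OCOC)c2[C@@H]1O
F6 | step 5 | (2S,3S)-5-acetyl-2-(2-hydroxy-1-iodopropan-2-yl)-4-(methoxymethoxy)-2,3-dihydro-1-benzofuran-3-yl acetate, both epimers at the new carbinol carbon | CC(O)(CI)[C@H]1Oc2ccc(C(C)=O)c(OCOC)c2[C@@H]1OC(C)=O
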